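**Assumptions:** (R)-(–)-carvone and (R)-(–)-linalool of high ee are the commercial chiral starting materials. Positions are given in dictyol numbering (C1/C5 ring fusion, C6 carbinol, C7 side-chain carbon, C10 exo-methylene carbon, C11/C14 THF carbons, C15 acetoxy carbon). Compounds are numbered in order of first appearance in the step list. The route is a paper design; nothing has been run.

## Retrosynthetic overview

1. Target ⇒ C6-O-silyl, C15-OH tetrahydrofuran; the THF (C11–O–C14, last ring) comes from Re(VII) syn-oxidative cyclization of the C11 tertiary alcohol onto the 14,15-alkene.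
2. Seven-membered ring (second ring) ⇒ C8–C9 bond by intramolecular Hosomi–Sakurai addition of a 2-(silylmethyl)allyl group to an α-methylene ketone.
3. α-Methylene ketone ⇒ C6–C7 bond between a linalool-derived alkenyllithium (carries C11) and a cyclopentenylidene ketene.
4. Ketene and cyclopentene (first ring) ⇒ photochemical Wolff ring contraction of a 6-diazocarvone; C1 comes from (R)-carvone, C11 from (R)-linalool, and C5, C6, C7, C14 are substrate-controlled.

## Route

**Step 1**
Reactants: 1, (R)-(–)-carvone
Product: 2, (5R)-5-(3-chloroprop-1-en-2-yl)-2-methylcyclohex-2-en-1-one (10-chlorocarvone)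
Conditions: Ca(OCl)2, solid CO2, CH2Cl2/H2O, 0 °C
Reagents that add atoms: calcium hypochlorite, [Ca+2].[O-]Cl.[O-]Cl
Why: Ene-type allylic chlorination by HOCl occurs only at the electron-rich isopropenyl group (the enone alkene is inert) and gives the 2-(chloromethyl)allyl unit without touching C5.

**Step 2**
Reactants: 2, 10-chlorocarvone
Product: 3, (5R)-2-methyl-5-[3-(trimethylsilyl)prop-1-en-2-yl]cyclohex-2-en-1-one
Conditions: Me3SiSiMe3, Pd(dba)2 (5 mol %), LiCl, DMF, 50 °C
Reagents that add atoms: hexamethyldisilane, C[Si](C)(C)[Si](C)(C)C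
Why: Pd-catalysed allylic silylation via a symmetrical 2-substituted π-allyl complex gives a single allylsilane under neutral conditions that leave the enone alone.

**Step 3**
Reactants: 3, allylsilane enone
Product: 4, (5S)-6-diazo-2-methyl-5-[3-(trimethylsilyl)prop-1-en-2-yl]cyclohex-2-en-1-one (descriptor changes by CIP priority only)
Conditions: LiHMDS, THF, –78 °C; CF3CO2CH2CF3; then MsN3, Et3N, H2O, MeCN, rt
Reagents that add atoms: methanesulfonyl azide, CS(=O)(=O)N=[N+]=[N-]
Why: Detrifluoroacetylative diazo transfer through the kinetic α′-enolate installs the diazo group at C6 of the enone; the adjacent stereocenter is not enolizable.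

**Step 4**
Reactants: 5, (R)-(–)-linalool
Product: 6, (3R)-3-hydroxy-3,7-dimethyloct-6-en-2-one
Conditions: PdCl2 (10 mol %), CuCl, O2 (1 atm), DMF/H2O 7:1, rt
Reagents that add atoms: water, O
Why: Tsuji–Wacker oxidation converts only the monosubstituted vinyl group (Markovnikov) into the methyl ketone; the trisubstituted alkene and the carbinol stereocenter are untouched.

**Step 5**
Reactants: 6, α-hydroxy methyl ketone
Product: 7, N′-[(2E,3R)-3-hydroxy-3,7-dimethyloct-6-en-2-ylidene]-2,4,6-triisopropylbenzenesulfonohydrazide
Conditions: TrisNHNH2, cat. HCl, THF, rt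
Reagents that add atoms: 2,4,6-triisopropylbenzenesulfonyl hydrazide, CC(C)c1cc(C(C)C)c(S(=O)(=O)NN)c(C(C)C)c1
Why: Hydrazone condensation gives the E isomer (sulfonamide syn to CH3), which is the geometry needed for Shapiro deprotonation at the methyl group.

**Step 6 (key step)**
Reactants: 4, diazo enone; 7, trisylhydrazone
Product: 8, (3R)-3-hydroxy-3,7-dimethyl-2-methylidene-1-{(1R,5R)-2-methyl-5-[3-(trimethylsilyl)prop-1-en-2-yl]cyclopent-2-en-1-yl}oct-6-en-1-one
Conditions: (a) 7, n-BuLi (3.0 equiv), THF/TMEDA, –78 → 0 °C, recool to –78 °C; (b) 4, hν (427 nm LED, flow), THF, –78 °C, ketene stream added to (a); (c) AcOH/BHT quench, –78 °C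
Reagents that add atoms: none
Why: Proposed new method: visible-light Wolff ring contraction of the α′-diazo enone (N2 loss with 1,2-shift of the alkenyl carbon forms the cyclopentene C4–C5 bond and an s-trans-locked vinylketene that cannot electrocyclize and persists at –78 °C), whose carbonyl carbon is captured by the Shapiro-derived alkenyllithium to form C6–C7, followed by kinetic C5-protonation of the dienolate anti to the C1 substituent to give the cis-1,5-disubstituted cyclopentene (C11 is carried unchanged from linalool); closest known reactions are photochemical Wolff generation of vinylketenes from α′-diazo enones and organolithium addition to isolated ketenes to give enolates.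

**Step 7**
Reactants: 8, allylsilane enone
Product: 9, (3aR,5S,8aR)-5-[(2R)-2-hydroxy-6-methylhept-5-en-2-yl]-3-methyl-8-methylidene-3a,5,6,7,8,8a-hexahydroazulen-4(1H)-one
Conditions: EtAlCl2 (2.5 equiv), CH2Cl2, –78 → –30 °C; aq. NaHCO3
Reagents that add atoms: none
Why: Intramolecular Hosomi–Sakurai conjugate addition of the 2-substituted allylsilane to the chelation-activated α-methylene ketone closes the seven-membered ring (C8–C9), and loss of silicon regenerates the exocyclic C10 methylene. C7 is set by protonation of the aluminium enolate on the convex α-face, and the allylsilane is far more nucleophilic than the side-chain trisubstituted alkene.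

**Step 8**
Reactants: 9, hydroazulenone
Product: 10, (3aR,4S,5R,8aR)-5-[(2R)-2-hydroxy-6-methylhept-5-en-2-yl]-3-methyl-8-methylidene-1,3a,4,5,6,7,8,8a-octahydroazulen-4-ol
Conditions: NaBH4, CeCl3·7H2O, MeOH, –40 °C
Reagents that add atoms: none
Why: Luche-type 1,2-reduction with external hydride attacks C6 from the convex α-face (the β-face is blocked by the cyclopentene and the C7 side chain), giving the 6β-alcohol cis to the side chain.

**Step 9**
Reactants: 10, diol
Product: 11, C6-O-triethylsilyl ether of 10 (tertiary C11-OH free)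
Conditions: TESOTf (1.1 equiv), 2,6-lutidine, CH2Cl2, –78 °C
Reagents that add atoms: triethylsilyl triflate, CC[Si](CC)(CC)OS(=O)(=O)C(F)(F)F
Why: Selective silylation of the secondary over the hindered tertiary alcohol masks C6-OH, so that it can neither form a perrhenate ester nor chelate rhenium in the next step.

**Step 10**
Reactants: 11, silyl ether / tertiary bishomoallylic alcohol
Product: 12, 2-[(2R,5R)-5-[(3aR,4S,5R,8aR)-3-methyl-8-methylidene-4-(triethylsilyloxy)-1,3a,4,5,6,7,8,8a-octahydroazulen-5-yl]-5-methyloxolan-2-yl]propan-2-ol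
Conditions: Re2O7 (1.5 equiv), 2,6-lutidine, CH2Cl2, 0 °C → rt; aq. NaHSO3/NaHCO3
Reagents that add atoms: rhenium(VII) oxide, O=[Re](=O)(=O)O[Re](=O)(=O)=O
Why: Hydroxyl-directed Re(VII) syn-oxidative cyclization (Kennedy type, [3+2] of the perrhenate ester onto the 14,15-alkene) forms the THF and the C15 tertiary alcohol. C14 is set trans to the bulky C7 substituent (methyl pseudo-axial), and the other alkenes have no tethered alkoxide and do not react.

**Step 11**
Reactants: 12, tertiary alcohol
Product: 13, C15 acetate of 12
Conditions: Ac2O, Et3N, DMAP, CH2Cl2, 35 °C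
Reagents that add atoms: acetic anhydride, CC(=O)OC(C)=O
Why: DMAP-catalysed acylation of the only free hydroxyl gives the tertiary acetate; no ketone or free secondary alcohol is present to compete.

**Step 12**
Reactants: 13, silyl ether acetate
Product: 14, 2-[(2R,5R)-5-[(3aR,4S,5R,8aR)-4-hydroxy-3-methyl-8-methylidene-1,3a,4,5,6,7,8,8a-octahydroazulen-5-yl]-5-methyloxolan-2-yl]propan-2-yl acetate
Conditions: HF·pyridine, THF/pyridine, 0 °C
Reagents that add atoms: none
Why: Fluoride cleavage of the TES ether liberates C6-OH without touching the tertiary acetate, the alkenes or any stereocenter.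

## Compound list

1 | (R)-(–)-carvone | CC1=CC[C@H](CC1=O)C(C)=C | starting material
2 | (5R)-10-chlorocarvone | CC1=CC[C@H](CC1=O)C(=C)CCl | intermediate
3 | (5R)-10-(trimethylsilyl)carvone | CC1=CC[C@H](CC1=O)C(=C)C[Si](C)(C)C | intermediate
4 | (5S)-6-diazo-10-(trimethylsilyl)carvone | CC1=CC[C@H](C(=[N+]=[N-])C1=O)C(=C)C[Si](C)(C)C | intermediate
5 | (R)-(–)-linalool | C=C[C@](C)(O)CCC=C(C)C | starting material
6 | (3R)-3-hydroxy-3,7-dimethyloct-6-en-2-one | CC(=O)[C@](C)(O)CCC=C(C)C | intermediate
7 | (E)-trisylhydrazone of 6 | C/C(=N\NS(=O)(=O)c1c(C(C)C)cc(C(C)C)cc1C(C)C)[C@](C)(O)CCC=C(C)C | intermediate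
8 | cis-cyclopentenyl α-methylene ketone (1R,5R; 3R side chain) | C=C(C[Si](C)(C)C)[C@@H]1CC=C(C)[C@@H]1C(=O)C(=C)[C@](C)(O)CCC=C(C)C | intermediate
9 | (3aR,5S,8aR)-hydroazulen-4-one with (2R)-hydroxyheptenyl side chain | C=C1CC[C@@H]([C@](C)(O)CCC=C(C)C)C(=O)[C@H]2C(C)=CC[C@@H]12 | intermediate
10 | (3aR,4S,5R,8aR)-6β,11-diol | C=C1CC[C@@H]([C@](C)(O)CCC=C(C)C)[C@@H](O)[C@H]2C(C)=CC[C@@H]12 | intermediate
11 | C6-O-TES ether of 10 | C=C1CC[C@@H]([C@](C)(O)CCC=C(C)C)[C@@H](O[Si](CC)(CC)CC)[C@H]2C(C)=CC[C@@H]12 | intermediate
12 | trans-THF C15 alcohol, C6-O-TES | C=C1CC[C@@H]([C@@]2(C)CC[C@H](C(C)(C)O)O2)[C@@H](O[Si](CC)(CC)CC)[C@H]2C(C)=CC[C@@H]12 | intermediate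
13 | C15 acetate, C6-O-TES | C=C1CC[C@@H]([C@@]2(C)CC[C@H](C(C)(C)OC(C)=O)O2)[C@@H](O[Si](CC)(CC)CC)[C@H]2C(C)=CC[C@@H]12 | intermediate
14 | 2-[(2R,5R)-5-[(3aR,4S,5R,8aR)-4-hydroxy-3-methyl-8-methylidene-1,3a,4,5,6,7,8,8a-octahydroazulen-5-yl]-5-methyloxolan-2-yl]propan-2-yl acetate | C=C1CC[C@@H]([C@@]2(C)CC[C@H](C(C)(C)OC(C)=O)O2)[C@@H](O)[C@H]2C(C)=CC[C@@H]12 | target

## Step count and risks

Total steps: 12. Longest linear sequence: 10 (steps 1, 2, 3, 6, 7, 8, 9, 10, 11, 12 from carvone).

Steps most likely to fail:

1. **Step 6 (proposed new ketene alkenylation).** The risks are O-acylation by the lithium alkoxide, over-addition, and C5 epimerization. Fallback with known chemistry: irradiate 4 in the presence of N,O-dimethylhydroxylamine to isolate the Weinreb amide (classical photo-Wolff with amine trapping), then add the Shapiro alkenyllithium (Weinreb ketone synthesis). If needed, C5 is reset by kinetic protonation of the potassium dienolate.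

2. **Step 7 (Sakurai seven-ring closure).** The risks are 1,2-addition to the carbonyl giving a cyclopentanol, and participation of the side-chain alkene. Fallback: reverse the bond order. Make C8–C9 first by alkylating the kinetic enolate of O-TES-protected 6 with the allylic chloride carried through ring contraction (2 → diazo → photo-Wolff in MeOH). Then close C6–C7 by intramolecular Nozaki–Hiyama–Kishi coupling of the derived enol triflate onto the C6 aldehyde, oxidize, and reduce 1,4 with Stryker's reagent to reach 9.

3. **Step 10 (Re oxidative cyclization).** The risks are C14 diastereoselectivity and acid-promoted side reactions. Fallback: switch to the radical Co(II)/O2 alkenol cyclization (Mukaiyama–Hartung, trans-selective) with BrCCl3 termination to the C15 bromide, followed by AgOAc solvolysis, which delivers 13 directly.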